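- L leaves Z with a time constant of 2.27 min, shorter than the 25 min over which E is fed, so you may hold L at its partition with Z and ask of each flask how far binding of E to L keeps up with the feed.

| setting | autumn | midnight | noon |
|---|---|---|---|
| E | 0.10 M (fed, over 25 min) | 0.10 M (fed, over 25 min) | 0.10 M (fed, over 25 min) |
| Z | 0.110 M | 0.220 M | 0.440 M |
| Q | 5.00 mM | 5.00 mM | 5.00 mM |
| time | 25 min | 25 min | 25 min |
| volume of the second phase over the first | 0.25 | 0.25 | 0.25 |

    L ⇌ Z, rate k1*([L] - [Z]/K1) per volume of the first phase (K1 = 1.4, k1 = 0.0019 s⁻¹)
    E + L ⇌ E.L (K2 = 36 L mol⁻¹, k2 = 0.020 L mol⁻¹ s⁻¹)
    E.L ⇌ J, rate k3*([E.L] - [J]/K3) per volume of the first phase (K3 = 0.33, k3 = 0.0022 s⁻¹)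
    E.L → X (k4 = 8.9 × 10⁻⁵ s⁻¹)
    L + Q → L.Q (k5 = 0.011 L mol⁻¹ s⁻¹)

- E.L is meant together with its J
- in the second phase: Z, J; everything else is in the first
- charges count per volume of the first phase; a concentration in a rate is the amount of a species over the volume of its own phase; every rate counts per litre of the first phase
- run time (autumn): 25 min

- which of these there is most of at the end, counted by the E in it, autumn (E / X / E.L)
- which of these there is most of at the end, counted by the E in it, midnight (E / X / E.L)
- which of these there is most of at the end, counted by the E in it, noon (E / X / E.L)
- final amount of the leader among these, as a percentage of the E charged, in autumn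
- final amount of the leader among these, as a percentage of the E charged, in midnight
- final amount of the leader among these, as a percentage of the E charged, in noon

- Solve the slow end first, where binding has caught up. Each E.L then carries its J in the second phase, so define the holding constant G, the pool of E.L with J per free E and per unit of free [L], an apparent association constant: G = 39.0 L mol⁻¹. At rest, pool/E = r, with r = G[L].

- At the fast end, nothing has bound and E is what was fed. To join the ends, let free E relax towards rest at λ = 0.020 L mol⁻¹ s⁻¹·([L] + 1/G). A steady feed over time T, with x = λT, leaves the free share f = (1 + r(1 − e^(−x))/x)/(1 + r), and E leads the pool while f stands above 0.5.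

- First estimate: nothing is used, so [L] is the Z charge over 1.35. Then f is 46.7% in autumn, 28.8% at midnight and 16.1% at noon.

- The objection is that the pool and Q draw on L. Subtracting the bound E of that estimate and the whole 5.00 mM of Q gives 66.8% in autumn, 39.3% at midnight and 19.6% at noon.

- Autumn has now crossed the line, and its subtraction overshot, so it needs one more pass, which gives 58.4%.

- A second objection is X. The half-life of E.L by step 4 is 130 min, longer than the run, and a pool growing steadily loses about 6.67% of itself. I therefore commit to E at 58.4% in autumn, E.L at 56.7% at midnight and E.L at 75.0% at noon.

- The forecast, a little apart from these figures, gives E at 56% in autumn, E.L at 60% at midnight and E.L at 77% at noon, and turns on “how far binding keeps up with the E feed as L is depleted”.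

- The flask gives E at 57.2% in autumn, E.L at 60.8% at midnight and E.L at 76.7% at noon, so the forecast stands. To prove it wrong, a run would need a changed leader or a leader's amount outside the forecast's stated range, and the simulated flasks show the leader changing between the Z charges of autumn, 0.110 M, and midnight, 0.220 M.

- Noon at 25.0 min is not at rest: its pool/E is 4.07 against G[L] = 10.1, so binding still lags. The noon flask left until 60.0 min reads 9.75 against 9.89. At ten times the time, 250 min, noon reads 9.62 against 9.77, so binding has caught up, yet the flask has kept moving: E.L has fallen from 76.7% to 31.7% and X has risen from 4.40% to 65.0%.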